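**Retrosynthetic overview**

- The plan rests on ring A: C1' carries the cinnamoyl C=O, the adjacent C2' a hydroxyl, and C6' next to C1' a methoxy group. The C2'–O and C1'–C(=O) bonds are made together by inserting a C1'–C2' aryne into the C–O bond of (E)-4-(allyloxy)cinnamic acid.
- The aryne precursor (C1' SiMe3, C2' OTf, C4' OPiv) comes from the 2-pyranyl-5-methoxyresorcinol by bromination, retro-Brook silyl shift, triflation and pivaloylation.
- The tetrahydropyran is closed at O1–C6 by an intramolecular SN2 displacement with inversion, after a Felkin–Anh ketone reduction has set C2. A trans-diaxial epoxide opening is not used, because any axial bond formation at C4 meets the C2 aryl group or the C6 side chain.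
- The open chain comes from a δ-lactone template: C6 from a catalytic asymmetric hetero-Diels–Alder reaction, C4 by trans cuprate addition of ring A, C3 by enolate hydroxylation.
- Ring order: dihydropyran/δ-lactone template (steps 3–4, opened in step 9), then the tetrahydropyran (step 13); the key step closes no ring.

Key step: step 19

Assumption: the sense of induction of the hetero-Diels–Alder catalyst is taken such that C6 of 5 is R; if it is the opposite, the enantiomeric catalyst is used.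

Abbreviations: ArA = 4-methoxy-2,6-bis(methoxymethoxy)phenyl; Pyr = (2S,3S,4S,6S)-2-[4-(allyloxy)phenyl]-6-{2-[4-(allyloxy)phenyl]ethyl}-3-(triisopropylsilyloxy)tetrahydro-2H-pyran-4-yl; ring A atoms are numbered as in the chalcone (C1' bears the carbonyl).

**Route**

Step 1
Reactants: 1 3-(4-hydroxyphenyl)propanoic acid
Product: 2 allyl 3-[4-(allyloxy)phenyl]propanoate
Conditions: allyl bromide (2.5 equiv), K2CO3, DMF, 60 °C
Reagents that add atoms: allyl bromide, C=CCBr
Why: Double O-alkylation of the carboxylate and the phenoxide (Williamson ether synthesis and carboxylate alkylation) protects the phenol as the allyl ether that is carried to the last step.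

Step 2
Reactants: 2 allyl 3-[4-(allyloxy)phenyl]propanoate
Product: 3 3-[4-(allyloxy)phenyl]propanal
Conditions: i-Bu2AlH (1.05 equiv), CH2Cl2, −78 °C
Reagents that add atoms: none
Why: At −78 °C the hydride stops at the tetrahedral aluminium hemiacetal of the ester, which gives the aldehyde on work-up (partial ester reduction), and the aryl allyl ether is inert.

Step 3
Reactants: 3 3-[4-(allyloxy)phenyl]propanal; 4 (E)-1-methoxybuta-1,3-diene
Product: 5 (2R,6R)-6-{2-[4-(allyloxy)phenyl]ethyl}-2-methoxy-5,6-dihydro-2H-pyran (2,6-cis)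
Conditions: 4 (3 equiv), CrCl(L) 3 mol % (L = tridentate Schiff base from (1S,2R)-1-aminoindan-2-ol and 3-(1-adamantyl)-2-hydroxy-5-methylbenzaldehyde; trivalent chromium), 4 Å sieves, neat, 23 °C
Reagents that add atoms: none
Why: Catalytic asymmetric hetero-Diels–Alder reaction of an unactivated aliphatic aldehyde with 1-methoxybutadiene, in which the chiral chromium Lewis acid selects the aldehyde face and should set C6 as R, while the endo transition state places the methoxy group cis to the side chain.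

Step 4
Reactants: 5 (2R,6R)-6-{2-[4-(allyloxy)phenyl]ethyl}-2-methoxy-5,6-dihydro-2H-pyran
Product: 6 (6R)-6-{2-[4-(allyloxy)phenyl]ethyl}-5,6-dihydro-2H-pyran-2-one
Conditions: CrO3, H2SO4, H2O, acetone, 0 °C
Reagents that add atoms: water, O
Why: Aqueous acid hydrolyses the allylic methyl acetal to the lactol, which chromic acid oxidises at once to the α,β-unsaturated δ-lactone (Jones oxidation), erasing the acetal stereocentre and leaving C6 untouched.

Step 5
Reactants: 7 5-methoxybenzene-1,3-diol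
Product: 8 1-methoxy-3,5-bis(methoxymethoxy)benzene
Conditions: MeOCH2Cl (2.5 equiv), i-Pr2NEt, CH2Cl2, 0 → 23 °C
Reagents that add atoms: chloromethyl methyl ether, COCCl
Why: Both phenols are alkylated to methoxymethyl acetals, which gives two ortho-directing groups that flank C2 for the lithiation of step 6.

Step 6
Reactants: 8 1-methoxy-3,5-bis(methoxymethoxy)benzene; 6 (6R)-6-{2-[4-(allyloxy)phenyl]ethyl}-5,6-dihydro-2H-pyran-2-one
Product: 12 (4R,6R)-6-{2-[4-(allyloxy)phenyl]ethyl}-4-(ArA)tetrahydro-2H-pyran-2-one (4,6-trans), via aryllithium 9 (not isolated), via lithium diarylcuprate 10 (not isolated), via silyl ketene acetal 11 (not isolated)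
Conditions: 8 (2.2 equiv), n-BuLi, THF, 0 °C; CuBr·SMe2 (1.05 equiv), −40 °C; 6, Me3SiCl, −78 → −30 °C; aq. NH4Cl/NH3
Reagents that add atoms: none
Why: Lithiation between the two methoxymethoxy groups (directed ortho-metalation), transmetalation to the diarylcuprate and silyl-chloride-accelerated conjugate addition deliver ring A to C4, the aryl group entering axially on the half-chair face opposite the pseudo-equatorial C6 side chain, so that C4 is set trans to C6 (4R).

Step 7
Reactants: 12 (4R,6R)-6-{2-[4-(allyloxy)phenyl]ethyl}-4-(ArA)tetrahydro-2H-pyran-2-one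
Product: 13 (3S,4S,6R)-6-{2-[4-(allyloxy)phenyl]ethyl}-3-hydroxy-4-(ArA)tetrahydro-2H-pyran-2-one
Conditions: KN(SiMe3)2, THF, −78 °C; 3-phenyl-2-(phenylsulfonyl)oxaziridine, −78 °C; aq. NH4Cl
Reagents that add atoms: 3-phenyl-2-(phenylsulfonyl)oxaziridine, O=S(=O)(N1OC1c1ccccc1)c1ccccc1
Why: The potassium lactone enolate is oxidised by the N-sulfonyloxaziridine on the face opposite the bulky C4 aryl group (enolate hydroxylation), which sets C3 as S with the hydroxyl trans to the aryl group.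

Step 8
Reactants: 13 (3S,4S,6R)-6-{2-[4-(allyloxy)phenyl]ethyl}-3-hydroxy-4-(ArA)tetrahydro-2H-pyran-2-one
Product: 14 (3S,4S,6R)-6-{2-[4-(allyloxy)phenyl]ethyl}-4-(ArA)-3-(triisopropylsilyloxy)tetrahydro-2H-pyran-2-one
Conditions: i-Pr3SiOTf, 2,6-lutidine, CH2Cl2, 0 → 23 °C
Reagents that add atoms: triisopropylsilyl trifluoromethanesulfonate, CC(C)[Si](OS(=O)(=O)C(F)(F)F)(C(C)C)C(C)C
Why: The silyl triflate silylates the hindered secondary alcohol, and the triisopropylsilyl ether is chosen because it does not chelate (needed in step 12) and does not migrate to a neighbouring alkoxide (needed in step 13).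

Step 9
Reactants: 14 (3S,4S,6R)-6-{2-[4-(allyloxy)phenyl]ethyl}-4-(ArA)-3-(triisopropylsilyloxy)tetrahydro-2H-pyran-2-one
Product: 15 (2S,3S,5R)-7-[4-(allyloxy)phenyl]-5-hydroxy-N-methoxy-N-methyl-3-(ArA)-2-(triisopropylsilyloxy)heptanamide
Conditions: MeNH(OMe)·HCl, i-PrMgCl, THF, −20 → 0 °C
Reagents that add atoms: N,O-dimethylhydroxylamine hydrochloride, CNOC.Cl
Why: The chloromagnesium amide opens the lactone by acyl substitution to the N-methoxy-N-methylamide (Weinreb amide) and frees the C5 hydroxyl without touching a stereocentre.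

Step 10
Reactants: 15 (2S,3S,5R)-7-[4-(allyloxy)phenyl]-5-hydroxy-N-methoxy-N-methyl-3-(ArA)-2-(triisopropylsilyloxy)heptanamide
Product: 16 (2S,3S,5R)-7-[4-(allyloxy)phenyl]-N-methoxy-N-methyl-3-(ArA)-5-(tosyloxy)-2-(triisopropylsilyloxy)heptanamide
Conditions: TsCl, Et3N, DMAP (cat.), CH2Cl2, 0 °C; used at once
Reagents that add atoms: p-toluenesulfonyl chloride, Cc1ccc(S(=O)(=O)Cl)cc1
Why: Sulfonylation of the only free hydroxyl, with retention, turns C5–O into the leaving group for the ring closure of step 13.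

Step 11
Reactants: 16 (2S,3S,5R)-7-[4-(allyloxy)phenyl]-N-methoxy-N-methyl-3-(ArA)-5-(tosyloxy)-2-(triisopropylsilyloxy)heptanamide; 17 1-(allyloxy)-4-bromobenzene
Product: 19 (2S,3S,5R)-1,7-bis[4-(allyloxy)phenyl]-3-(ArA)-1-oxo-2-(triisopropylsilyloxy)heptan-5-yl 4-methylbenzenesulfonate, via aryllithium 18 (not isolated)
Conditions: 17 (1.6 equiv), n-BuLi, THF, −78 °C; then 16, −78 °C; aq. NH4Cl
Reagents that add atoms: none
Why: Bromine–lithium exchange gives the aryllithium, which adds once to the N-methoxy-N-methylamide through a stable chelated tetrahedral intermediate (Weinreb ketone synthesis) at a temperature where the secondary tosylate is inert.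

Step 12
Reactants: 19 (2S,3S,5R)-1,7-bis[4-(allyloxy)phenyl]-3-(ArA)-1-oxo-2-(triisopropylsilyloxy)heptan-5-yl 4-methylbenzenesulfonate
Product: 20 (1S,2S,3S,5R)-1,7-bis[4-(allyloxy)phenyl]-1-hydroxy-3-(ArA)-2-(triisopropylsilyloxy)heptan-5-yl 4-methylbenzenesulfonate
Conditions: LiBH(s-Bu)3, THF, −78 °C; aq. NH4Cl
Reagents that add atoms: none
Why: Reduction of the α-silyloxy aryl ketone by a bulky, non-chelating hydride follows the polar Felkin–Anh model, with the C–OSi bond anti to the incoming hydride, and should give the 1,2-syn alcohol, which sets the carbinol carbon as S.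

Step 13
Reactants: 20 (1S,2S,3S,5R)-1,7-bis[4-(allyloxy)phenyl]-1-hydroxy-3-(ArA)-2-(triisopropylsilyloxy)heptan-5-yl 4-methylbenzenesulfonate
Product: 21 {[(2S,3S,4S,6S)-2-[4-(allyloxy)phenyl]-6-{2-[4-(allyloxy)phenyl]ethyl}-4-(ArA)tetrahydro-2H-pyran-3-yl]oxy}triisopropylsilane (= Pyr–ArA with ring A as its bis(methoxymethyl) ether)
Conditions: KN(SiMe3)2 (1.1 equiv), THF, 0 → 23 °C
Reagents that add atoms: none
Why: Intramolecular Williamson etherification, in which the benzylic alkoxide displaces the tosylate in a 6-exo-tet SN2 reaction with inversion (R to S), closes the tetrahydropyran with the C6 side chain cis to the C4 aryl group and trans to the C2 aryl group.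

Step 14
Reactants: 21 Pyr-substituted 1-methoxy-3,5-bis(methoxymethoxy)benzene
Product: 22 2-bromo-1-methoxy-3,5-bis(methoxymethoxy)-4-(Pyr)benzene (bromine at C1' of ring A)
Conditions: NBS (1.0 equiv), MeCN, −20 °C, dark
Reagents that add atoms: N-bromosuccinimide, O=C1CCC(=O)N1Br
Why: Electrophilic aromatic bromination takes place on the trioxygenated ring A, far more electron-rich than the two allyloxyphenyl rings, at one of its two equivalent positions between a methoxymethoxy and the methoxy group.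

Step 15
Reactants: 22 2-bromo-1-methoxy-3,5-bis(methoxymethoxy)-4-(Pyr)benzene
Product: 23 4-bromo-5-methoxy-2-(Pyr)benzene-1,3-diol
Conditions: Me3SiOTf, 2,2'-bipyridyl, CH2Cl2, 0 °C; then H2O, 23 °C
Reagents that add atoms: none
Why: The silyl triflate–bipyridyl pair converts aryl methoxymethyl ethers into pyridinium-type intermediates that water hydrolyses to the phenols without free acid, so the p-alkoxybenzylic C2–O bond, the silyl ether and the allyl ethers are not ionised or cleaved.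

Step 16
Reactants: 23 4-bromo-5-methoxy-2-(Pyr)benzene-1,3-diol
Product: 27 3-hydroxy-5-methoxy-2-(Pyr)-6-(trimethylsilyl)phenyl trifluoromethanesulfonate, via bis(trimethylsilyl) ether 24 (not isolated), via lithium phenoxide 25 (not isolated), via silyl ether triflate 26 (not isolated)
Conditions: (Me3Si)2NH, THF, 65 °C, then evaporate; n-BuLi (1.05 equiv), THF, −78 °C; Tf2O, −78 → 0 °C; aq. NaHCO3
Reagents that add atoms: hexamethyldisilazane, C[Si](C)(C)N[Si](C)(C)C; trifluoromethanesulfonic anhydride, O=S(=O)(OS(=O)(=O)C(F)(F)F)C(F)(F)F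
Why: After O-silylation of both phenols, bromine–lithium exchange at C1' triggers a 1,3 O-to-C silyl shift (retro-Brook rearrangement) from the only adjacent silyloxy group, so the lithium phenoxide that Tf2O then sulfonylates is the one at C2', and the remaining C4' silyl ether is hydrolysed on work-up.

Step 17
Reactants: 27 3-hydroxy-5-methoxy-2-(Pyr)-6-(trimethylsilyl)phenyl trifluoromethanesulfonate
Product: 28 5-methoxy-2-(Pyr)-3-[(trifluoromethylsulfonyl)oxy]-4-(trimethylsilyl)phenyl pivalate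
Conditions: PivCl, Et3N, DMAP (cat.), CH2Cl2, 0 °C
Reagents that add atoms: pivaloyl chloride, CC(C)(C)C(Cl)=O
Why: Acylation of the free C4' phenol masks the last nucleophilic oxygen as an ester that fluoride does not cleave.

Step 18
Reactants: 29 (E)-4-hydroxycinnamic acid
Product: 31 (E)-3-[4-(allyloxy)phenyl]prop-2-enoic acid, via allyl ester 30 (not isolated)
Conditions: allyl bromide (2.5 equiv), K2CO3, DMF, 60 °C; then NaOH, MeOH/H2O, 23 °C; HCl to pH 2
Reagents that add atoms: allyl bromide, C=CCBr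
Why: Allylation of both acidic groups followed by saponification of the allyl ester leaves the aryl allyl ether and the E-alkene intact and returns the free acid.

Step 19
Reactants: 28 5-methoxy-2-(Pyr)-3-[(trifluoromethylsulfonyl)oxy]-4-(trimethylsilyl)phenyl pivalate; 31 (E)-3-[4-(allyloxy)phenyl]prop-2-enoic acid
Product: 33 4-{(E)-3-[4-(allyloxy)phenyl]prop-2-enoyl}-3-hydroxy-5-methoxy-2-(Pyr)phenyl pivalate, via cesium carboxylate 32 (not isolated)
Conditions: 31 (2 equiv), Cs2CO3 (1 equiv), THF/MeOH, then evaporate and dry; 28, CsF (3 equiv), 18-crown-6 (0.3 equiv), THF, 70 °C, sealed; aq. NH4Cl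
Reagents that add atoms: none
Why: Fluoride attacks the C1' trimethylsilyl group and triflate leaves from C2' to give the C1'–C2' aryne; the cinnamate oxygen adds at C2', and the aryl anion formed at C1' attacks the ester carbonyl through a four-membered alkoxide that opens to the ortho-acyl phenoxide, so the C2'–O and C1'–C(=O) bonds form in one operation. The closest known reaction type is the insertion of arynes from ortho-silylaryl triflates into the C–O bond of carboxylic acids to give ortho-hydroxyaryl ketones, which ends in an anionic ortho-Fries-type acyl shift. No ring is closed and no stereocentre is formed; the four pyran stereocentres and the E-alkene are spectators. The step needs oxygen attack at C2' and not at C1': the C6' methoxy group polarises the aryne so that the nucleophile enters at the remote carbon C2' and the charge develops at C1' next to the C–OMe bond, while the pyranyl group on C3' opposes this sterically. The carboxylate is used as its pre-formed cesium salt in an aprotic solvent so that the aryl anion is not protonated before the acyl shift, and the C4' pivalate and the C3 silyl ether keep the other oxygens from trapping the aryne. Any flavanone formed by oxa-Michael closure of the product phenoxide is reopened in step 21.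

Step 20
Reactants: 33 4-{(E)-3-[4-(allyloxy)phenyl]prop-2-enoyl}-3-hydroxy-5-methoxy-2-(Pyr)phenyl pivalate
Product: 34 4-{(E)-3-[4-(allyloxy)phenyl]prop-2-enoyl}-3-hydroxy-5-methoxy-2-[(2S,3S,4S,6S)-2-[4-(allyloxy)phenyl]-6-{2-[4-(allyloxy)phenyl]ethyl}-3-hydroxytetrahydro-2H-pyran-4-yl]phenyl pivalate
Conditions: n-Bu4NF, AcOH (1:1), THF, 23 → 40 °C
Reagents that add atoms: none
Why: Buffered fluoride cleaves the Si–O bond of the secondary triisopropylsilyl ether (desilylation) without base-induced change at the chalcone or the pivalate.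

Step 21
Reactants: 34 C3-hydroxy chalcone tris(allyl ether) pivalate
Product: 35 CNP0310862.1, (E)-1-{2,4-dihydroxy-3-[(2S,3S,4S,6S)-3-hydroxy-2-(4-hydroxyphenyl)-6-[2-(4-hydroxyphenyl)ethyl]tetrahydro-2H-pyran-4-yl]-6-methoxyphenyl}-3-(4-hydroxyphenyl)prop-2-en-1-one
Conditions: Pd(PPh3)4 (10 mol %), K2CO3, MeOH, degassed, 23 °C; then AcOH to pH 6, 0 °C
Reagents that add atoms: none
Why: Zerovalent palladium ionises the three aryl allyl ethers to π-allyl complexes that methanol traps, K2CO3 in methanol cleaves the aryl pivalate by transesterification and opens any flavanone to the chalcone phenoxide, and mild acidification should return the chalcone with all four stereocentres untouched.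

**Compound list**

1 | 3-(4-hydroxyphenyl)propanoic acid | OC(=O)CCc1ccc(O)cc1 | starting material
2 | allyl 3-[4-(allyloxy)phenyl]propanoate | C=CCOC(=O)CCc1ccc(OCC=C)cc1 | intermediate
3 | 3-[4-(allyloxy)phenyl]propanal | O=CCCc1ccc(OCC=C)cc1 | intermediate
4 | (E)-1-methoxybuta-1,3-diene | CO/C=C/C=C | starting material
5 | (2R,6R)-6-{2-[4-(allyloxy)phenyl]ethyl}-2-methoxy-5,6-dihydro-2H-pyran | CO[C@H]1C=CC[C@@H](CCc2ccc(OCC=C)cc2)O1 | intermediate
6 | (6R)-6-{2-[4-(allyloxy)phenyl]ethyl}-5,6-dihydro-2H-pyran-2-one | O=C1C=CC[C@@H](CCc2ccc(OCC=C)cc2)O1 | intermediate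
7 | 5-methoxybenzene-1,3-diol | COc1cc(O)cc(O)c1 | starting material
8 | 1-methoxy-3,5-bis(methoxymethoxy)benzene | COCOc1cc(OC)cc(OCOC)c1 | intermediate
9 | [4-methoxy-2,6-bis(methoxymethoxy)phenyl]lithium | [Li]c1c(OCOC)cc(OC)cc1OCOC | intermediate
10 | lithium bis[4-methoxy-2,6-bis(methoxymethoxy)phenyl]cuprate | [Li+].COCOc1cc(OC)cc(OCOC)c1[Cu-]c1c(OCOC)cc(OC)cc1OCOC | intermediate
11 | (2R,4R)-2-{2-[4-(allyloxy)phenyl]ethyl}-4-(ArA)-6-(trimethylsilyloxy)-3,4-dihydro-2H-pyran | COCOc1cc(OC)cc(OCOC)c1[C@@H]1C[C@@H](CCc2ccc(OCC=C)cc2)OC(O[Si](C)(C)C)=C1 | intermediate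
12 | (4R,6R)-6-{2-[4-(allyloxy)phenyl]ethyl}-4-(ArA)tetrahydro-2H-pyran-2-one | COCOc1cc(OC)cc(OCOC)c1[C@@H]1C[C@@H](CCc2ccc(OCC=C)cc2)OC(=O)C1 | intermediate
13 | (3S,4S,6R)-6-{2-[4-(allyloxy)phenyl]ethyl}-3-hydroxy-4-(ArA)tetrahydro-2H-pyran-2-one | COCOc1cc(OC)cc(OCOC)c1[C@@H]1C[C@@H](CCc2ccc(OCC=C)cc2)OC(=O)[C@H]1O | intermediate
14 | (3S,4S,6R)-6-{2-[4-(allyloxy)phenyl]ethyl}-4-(ArA)-3-(triisopropylsilyloxy)tetrahydro-2H-pyran-2-one | COCOc1cc(OC)cc(OCOC)c1[C@@H]1C[C@@H](CCc2ccc(OCC=C)cc2)OC(=O)[C@H]1O[Si](C(C)C)(C(C)C)C(C)C | intermediate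
15 | (2S,3S,5R)-7-[4-(allyloxy)phenyl]-5-hydroxy-N-methoxy-N-methyl-3-(ArA)-2-(triisopropylsilyloxy)heptanamide | CON(C)C(=O)[C@@H](O[Si](C(C)C)(C(C)C)C(C)C)[C@H](c1c(OCOC)cc(OC)cc1OCOC)C[C@H](O)CCc1ccc(OCC=C)cc1 | intermediate
16 | (2S,3S,5R)-7-[4-(allyloxy)phenyl]-N-methoxy-N-methyl-3-(ArA)-5-(tosyloxy)-2-(triisopropylsilyloxy)heptanamide | CON(C)C(=O)[C@@H](O[Si](C(C)C)(C(C)C)C(C)C)[C@H](c1c(OCOC)cc(OC)cc1OCOC)C[C@H](OS(=O)(=O)c1ccc(C)cc1)CCc1ccc(OCC=C)cc1 | intermediate
17 | 1-(allyloxy)-4-bromobenzene | Brc1ccc(OCC=C)cc1 | starting material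
18 | [4-(allyloxy)phenyl]lithium | [Li]c1ccc(OCC=C)cc1 | intermediate
19 | (2S,3S,5R)-1,7-bis[4-(allyloxy)phenyl]-3-(ArA)-1-oxo-2-(triisopropylsilyloxy)heptan-5-yl 4-methylbenzenesulfonate | C=CCOc1ccc(cc1)C(=O)[C@@H](O[Si](C(C)C)(C(C)C)C(C)C)[C@H](c1c(OCOC)cc(OC)cc1OCOC)C[C@H](OS(=O)(=O)c1ccc(C)cc1)CCc1ccc(OCC=C)cc1 | intermediate
20 | (1S,2S,3S,5R)-1,7-bis[4-(allyloxy)phenyl]-1-hydroxy-3-(ArA)-2-(triisopropylsilyloxy)heptan-5-yl 4-methylbenzenesulfonate | C=CCOc1ccc(cc1)[C@H](O)[C@@H](O[Si](C(C)C)(C(C)C)C(C)C)[C@H](c1c(OCOC)cc(OC)cc1OCOC)C[C@H](OS(=O)(=O)c1ccc(C)cc1)CCc1ccc(OCC=C)cc1 | intermediate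
21 | {[(2S,3S,4S,6S)-2-[4-(allyloxy)phenyl]-6-{2-[4-(allyloxy)phenyl]ethyl}-4-(ArA)tetrahydro-2H-pyran-3-yl]oxy}triisopropylsilane | COCOc1cc(OC)cc(OCOC)c1[C@@H]1C[C@H](CCc2ccc(OCC=C)cc2)O[C@@H](c2ccc(OCC=C)cc2)[C@H]1O[Si](C(C)C)(C(C)C)C(C)C | intermediate
22 | 2-bromo-1-methoxy-3,5-bis(methoxymethoxy)-4-(Pyr)benzene | COCOc1cc(OC)c(Br)c(OCOC)c1[C@@H]1C[C@H](CCc2ccc(OCC=C)cc2)O[C@@H](c2ccc(OCC=C)cc2)[C@H]1O[Si](C(C)C)(C(C)C)C(C)C | intermediate
23 | 4-bromo-5-methoxy-2-(Pyr)benzene-1,3-diol | COc1cc(O)c([C@@H]2C[C@H](CCc3ccc(OCC=C)cc3)O[C@@H](c3ccc(OCC=C)cc3)[C@H]2O[Si](C(C)C)(C(C)C)C(C)C)c(O)c1Br | intermediate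
24 | 2-bromo-1-methoxy-4-(Pyr)-3,5-bis(trimethylsilyloxy)benzene | COc1cc(O[Si](C)(C)C)c([C@@H]2C[C@H](CCc3ccc(OCC=C)cc3)O[C@@H](c3ccc(OCC=C)cc3)[C@H]2O[Si](C(C)C)(C(C)C)C(C)C)c(O[Si](C)(C)C)c1Br | intermediate
25 | lithium 3-methoxy-6-(Pyr)-2-(trimethylsilyl)-5-(trimethylsilyloxy)phenoxide | [Li+].COc1cc(O[Si](C)(C)C)c([C@@H]2C[C@H](CCc3ccc(OCC=C)cc3)O[C@@H](c3ccc(OCC=C)cc3)[C@H]2O[Si](C(C)C)(C(C)C)C(C)C)c([O-])c1[Si](C)(C)C | intermediate
26 | 5-methoxy-2-(Pyr)-6-(trimethylsilyl)-3-(trimethylsilyloxy)phenyl trifluoromethanesulfonate | COc1cc(O[Si](C)(C)C)c([C@@H]2C[C@H](CCc3ccc(OCC=C)cc3)O[C@@H](c3ccc(OCC=C)cc3)[C@H]2O[Si](C(C)C)(C(C)C)C(C)C)c(OS(=O)(=O)C(F)(F)F)c1[Si](C)(C)C | intermediate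
27 | 3-hydroxy-5-methoxy-2-(Pyr)-6-(trimethylsilyl)phenyl trifluoromethanesulfonate | COc1cc(O)c([C@@H]2C[C@H](CCc3ccc(OCC=C)cc3)O[C@@H](c3ccc(OCC=C)cc3)[C@H]2O[Si](C(C)C)(C(C)C)C(C)C)c(OS(=O)(=O)C(F)(F)F)c1[Si](C)(C)C | intermediate
28 | 5-methoxy-2-(Pyr)-3-[(trifluoromethylsulfonyl)oxy]-4-(trimethylsilyl)phenyl pivalate | COc1cc(OC(=O)C(C)(C)C)c([C@@H]2C[C@H](CCc3ccc(OCC=C)cc3)O[C@@H](c3ccc(OCC=C)cc3)[C@H]2O[Si](C(C)C)(C(C)C)C(C)C)c(OS(=O)(=O)C(F)(F)F)c1[Si](C)(C)C | intermediate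
29 | (E)-4-hydroxycinnamic acid | OC(=O)/C=C/c1ccc(O)cc1 | starting material
30 | allyl (E)-3-[4-(allyloxy)phenyl]prop-2-enoate | C=CCOC(=O)/C=C/c1ccc(OCC=C)cc1 | intermediate
31 | (E)-3-[4-(allyloxy)phenyl]prop-2-enoic acid | C=CCOc1ccc(/C=C/C(=O)O)cc1 | intermediate
32 | cesium (E)-3-[4-(allyloxy)phenyl]prop-2-enoate | [Cs+].[O-]C(=O)/C=C/c1ccc(OCC=C)cc1 | intermediate
33 | 4-{(E)-3-[4-(allyloxy)phenyl]prop-2-enoyl}-3-hydroxy-5-methoxy-2-(Pyr)phenyl pivalate | COc1cc(OC(=O)C(C)(C)C)c([C@@H]2C[C@H](CCc3ccc(OCC=C)cc3)O[C@@H](c3ccc(OCC=C)cc3)[C@H]2O[Si](C(C)C)(C(C)C)C(C)C)c(O)c1C(=O)/C=C/c1ccc(OCC=C)cc1 | intermediate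
34 | 4-{(E)-3-[4-(allyloxy)phenyl]prop-2-enoyl}-3-hydroxy-5-methoxy-2-[(2S,3S,4S,6S)-2-[4-(allyloxy)phenyl]-6-{2-[4-(allyloxy)phenyl]ethyl}-3-hydroxytetrahydro-2H-pyran-4-yl]phenyl pivalate | COc1cc(OC(=O)C(C)(C)C)c([C@@H]2C[C@H](CCc3ccc(OCC=C)cc3)O[C@@H](c3ccc(OCC=C)cc3)[C@H]2O)c(O)c1C(=O)/C=C/c1ccc(OCC=C)cc1 | intermediate
35 | CNP0310862.1, (E)-1-{2,4-dihydroxy-3-[(2S,3S,4S,6S)-3-hydroxy-2-(4-hydroxyphenyl)-6-[2-(4-hydroxyphenyl)ethyl]tetrahydro-2H-pyran-4-yl]-6-methoxyphenyl}-3-(4-hydroxyphenyl)prop-2-en-1-one | COc1cc(O)c([C@@H]2C[C@H](CCc3ccc(O)cc3)O[C@@H](c3ccc(O)cc3)[C@H]2O)c(O)c1C(=O)/C=C/c1ccc(O)cc1 | target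

**Totals**

Total step count: 21. Longest linear sequence: 19 steps (steps 1–4, 6–17 and 19–21).

**Steps most likely to fail**

Step 19. The carboxylate may add at C1' instead of C2' if the steric push of the C3' pyranyl group outweighs the polarisation by the C6' methoxy group, or the aryl anion may be protonated before the acyl shift and stop at the aryl ester. The fallback sets out from bromide 22 and acid 31 and returns at 33. Acid 31 is converted through its acid chloride ((COCl)2, DMF cat.; then MeNH(OMe)·HCl, pyridine) into (E)-3-[4-(allyloxy)phenyl]-N-methoxy-N-methylprop-2-enamide F1. Bromine–lithium exchange on 22 (n-BuLi, THF, −78 °C) and 1,2-addition of the C1' aryllithium to F1 should give (E)-3-[4-(allyloxy)phenyl]-1-[6-methoxy-2,4-bis(methoxymethoxy)-3-(Pyr)phenyl]prop-2-en-1-one F2. Me3SiOTf/2,2'-bipyridyl and then water should free both ring A phenols to (E)-3-[4-(allyloxy)phenyl]-1-[2,4-dihydroxy-6-methoxy-3-(Pyr)phenyl]prop-2-en-1-one F3. PivCl (1.0 equiv), Et3N, CH2Cl2, −20 °C should then acylate the C4' hydroxyl in preference to the C2' hydroxyl, which is hydrogen-bonded to the ketone, and so reach 33.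

Step 6. The doubly ortho-substituted cuprate may add too slowly to the lactone, so that enolisation or attack at the carbonyl takes over. The fallback sets out from acetal 5 and aryllithium 9 (made from 8) and returns at 13. The arylcopper–BF3 reagent (9, CuBr·SMe2, BF3·OEt2, Et2O, −78 °C) should displace the allylic methoxy group of 5 in an anti SN2' reaction, the aryl group entering at C4 on the face opposite the leaving group and hence trans to the side chain, to give (2R,4R)-2-{2-[4-(allyloxy)phenyl]ethyl}-4-(ArA)-3,4-dihydro-2H-pyran F4. Dimethyldioxirane (acetone, −40 °C) should epoxidise the enol ether anti to the C4 aryl group, and aqueous work-up should open the epoxide to (3S,4S,6R)-6-{2-[4-(allyloxy)phenyl]ethyl}-4-(ArA)tetrahydro-2H-pyran-2,3-diol F5. Ag2CO3 on Celite in refluxing toluene should oxidise the lactol selectively to the hydroxy lactone 13.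

Step 16. Sulfonylation of the phenoxide flanked by the silylated C1' and the pyranyl-bearing C3' may stall, or butyllithium may attack a silyl ether or an allyl group before the exchange is complete. The fallback sets out from 21 and returns at 28. Directed ortho-lithiation of 21 at C1', between a methoxymethoxy and the methoxy group (s-BuLi, TMEDA, THF, −78 °C), and quench with Me3SiCl should give 1-methoxy-3,5-bis(methoxymethoxy)-4-(Pyr)-2-(trimethylsilyl)benzene F6. Me3SiOTf/2,2'-bipyridyl and then water should remove both methoxymethyl groups without protodesilylation to give 5-methoxy-2-(Pyr)-4-(trimethylsilyl)benzene-1,3-diol F7. PivCl (1.0 equiv), Et3N, −20 °C should acylate the less hindered C4' hydroxyl to give 3-hydroxy-5-methoxy-2-(Pyr)-4-(trimethylsilyl)phenyl pivalate F8. Tf2O, pyridine, CH2Cl2, 0 °C should then sulfonylate the remaining C2' hydroxyl to give 28.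

Further compounds
F1 | step 19 | (E)-3-[4-(allyloxy)phenyl]-N-methoxy-N-methylprop-2-enamide | CON(C)C(=O)/C=C/c1ccc(OCC=C)cc1
F2 | step 19 | (E)-3-[4-(allyloxy)phenyl]-1-[6-methoxy-2,4-bis(methoxymethoxy)-3-(Pyr)phenyl]prop-2-en-1-one | COCOc1cc(OC)c(C(=O)/C=C/c2ccc(OCC=C)cc2)c(OCOC)c1[C@@H]1C[C@H](CCc2ccc(OCC=C)cc2)O[C@@H](c2ccc(OCC=C)cc2)[C@H]1O[Si](C(C)C)(C(C)C)C(C)C
F3 | step 19 | (E)-3-[4-(allyloxy)phenyl]-1-[2,4-dihydroxy-6-methoxy-3-(Pyr)phenyl]prop-2-en-1-one | COc1cc(O)c([C@@H]2C[C@H](CCc3ccc(OCC=C)cc3)O[C@@H](c3ccc(OCC=C)cc3)[C@H]2O[Si](C(C)C)(C(C)C)C(C)C)c(O)c1C(=O)/C=C/c1ccc(OCC=C)cc1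
F4 | step 6 | (2R,4R)-2-{2-[4-(allyloxy)phenyl]ethyl}-4-(ArA)-3,4-dihydro-2H-pyran | COCOc1cc(OC)cc(OCOC)c1[C@@H]1C[C@@H](CCc2ccc(OCC=C)cc2)OC=C1
F5 | step 6 | (3S,4S,6R)-6-{2-[4-(allyloxy)phenyl]ethyl}-4-(ArA)tetrahydro-2H-pyran-2,3-diol | COCOc1cc(OC)cc(OCOC)c1[C@@H]1C[C@@H](CCc2ccc(OCC=C)cc2)OC(O)[C@H]1O
F6 | step 16 | 1-methoxy-3,5-bis(methoxymethoxy)-4-(Pyr)-2-(trimethylsilyl)benzene | COCOc1cc(OC)c([Si](C)(C)C)c(OCOC)c1[C@@H]1C[C@H](CCc2ccc(OCC=C)cc2)O[C@@H](c2ccc(OCC=C)cc2)[C@H]1O[Si](C(C)C)(C(C)C)C(C)C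
F7 | step 16 | 5-methoxy-2-(Pyr)-4-(trimethylsilyl)benzene-1,3-diol | COc1cc(O)c([C@@H]2C[C@H](CCc3ccc(OCC=C)cc3)O[C@@H](c3ccc(OCC=C)cc3)[C@H]2O[Si](C(C)C)(C(C)C)C(C)C)c(O)c1[Si](C)(C)C
F8 | step 16 | 3-hydroxy-5-methoxy-2-(Pyr)-4-(trimethylsilyl)phenyl pivalate | COc1cc(OC(=O)C(C)(C)C)c([C@@H]2C[C@H](CCc3ccc(OCC=C)cc3)O[C@@H](c3ccc(OCC=C)cc3)[C@H]2O[Si](C(C)C)(C(C)C)C(C)C)c(O)c1[Si](C)(C)C
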